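## Analysis of the target

Cathayanon I is a dihydroflavonol. Ring C is a chroman-4-one fused to the phloroglucinol-type ring A (hydroxyls at C5 and C7); it carries a hydroxyl at C3 and, at C2, a 2',4'-dihydroxyphenyl ring B with 3-methylbut-2-enyl (prenyl) groups at C3' and C5'. The only stereocentres are C2 and C3, both R, with the aryl group and the hydroxyl trans and both equatorial, which is also the more stable relative configuration. C2 is a benzylic aryl ether carbon whose bond to O1 can open to a quinone methide whenever the 2'- or 4'-hydroxyl is free and base or heat is applied. C3 is the carbinol of an α-ketol that base can enolise, oxidise to the flavonol or contract to a benzofuranone. The two ortho-prenylphenol units close to 2,2-dimethylchromans under acid and to chromenes under oxidants, so the end game has to be neutral and non-oxidising. The five hydroxyls differ clearly: 7-OH is the most acidic (vinylogous acid of the C4 ketone), 2'- and 4'-OH are ordinary resorcinol phenols, 5-OH is hydrogen-bonded to the ketone, and 3-OH is aliphatic. The difficulty is therefore not the skeleton, which (2R,3R)-dihydromorin already holds with both stereocentres, but putting two prenyl groups on exactly C3' and C5' under conditions the dihydroflavonol survives. The feature used is that ring B is a 4-substituted resorcinol: C3' is ortho to both O2' and O4', C5' is ortho to O4', C1' is blocked by C2 and C6' is meta to both oxygens, so each prenyl-bearing carbon has an oxygen neighbour from which a C5 unit can be delivered by a [3,3] shift.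

## Retrosynthetic reasoning

**14 to 13 (O7–Si).** The last bond cut is the silicon–oxygen bond at O7. The target 14 is too acid-, base- and oxidant-sensitive for anything but a protecting-group removal at the end. A silyl ether on the electron-poor 7-oxygen leaves under buffered fluoride, which touches neither the prenyl groups nor the α-ketol. This leads back to the 7-O-silyl ether 13.

**13 to 9 (C3'–C1'' and C5'–C1'').** Both aryl–CH2 bonds of the prenyl groups are cut together and transposed into O–C(CH3)2 bonds of tertiary allyl ethers on O2' and O4', giving 9. The cut is made here because the carbons to be substituted are defined by their relation to the two ring B oxygens, and a sigmatropic shift can only deliver carbon ortho to the oxygen it starts from. Ring A, which an electrophilic prenylation would attack at C6 and C8, is left alone. The gain is two skeletal bonds in one neutral, reagent-free operation on a compound that already contains rings A, B and C and both stereocentres. The forward reaction has to send the 2'-allyl unit to C3' and the 4'-allyl unit to C5', each with a single allylic inversion so that the tertiary ether ends as a primary prenyl group.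

**9 to 3 and 7 (two O–C bonds).** The two tertiary ether bonds of 9 are cut to the diphenol 3 and two molecules of the tertiary allyl carbonate 7. A palladium-catalysed allylic etherification with a carbonate is preferred to a base-mediated alkylation because it needs no free base. This matters because 3 has free 2'- and 4'-hydroxyls that, as phenoxides, would open ring C at C2. The forward step must alkylate the two resorcinol hydroxyls at the tertiary allyl terminus and leave the chelated 5-OH and the aliphatic 3-OH alone.

**7 to 4 and 5.** The carbonate 7 is cut at its acyl–oxygen bond to the tertiary allylic alcohol 4 and the dicarbonate 5. This is a one-step side branch that keeps the route independent of the supply of 7.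

**3 to 1 and 2 (O7–Si).** The silyl ether 3 is cut to (2R,3R)-dihydromorin 1 and the silyl chloride 2. O7 has to be capped because, as the most acidic phenol, it would otherwise be allylated first and would then send a prenyl group to C8 or C6. The same acidity is what allows it to be silylated selectively with one equivalent of 2.

## Alternatives that were turned down

**Alternative 1:** The cut is the C4a–C8a bond of ring A, so that the phloroglucinol ring is made from an open chain in the way a polyketide synthase does.
- Key step: the substrate is the methyl 3,5,7-trioxoheptanoate A2, whose C7 ketone carries the future C3 and C2 as a trans-acetonide together with the diprenylated ring B as its bis(methoxymethyl) ether. Mg(OMe)2 would hold A2 as a chelated polyenolate in which the carbon between the C5 and C7 ketones attacks the ester carbon. Loss of methoxide and enolisation would give the acylphloroglucinol A1. Ring C would then be closed between a phenol oxygen and the benzylic carbon after removal of the acetonide, and the acetals taken off.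
- For it: no natural precursor is needed. The diol stereocentres come from a dependable asymmetric dihydroxylation. The two ortho hydroxyls of A1 are equivalent, so closure of ring C is unambiguous. The prenyl groups are in place before any sensitive ring exists.
- Against it: polyketo esters such as A2 are labile and tend to lactonise to a hydroxypyranone or to close by aldol reaction to a resorcylate. The α-alkoxy ketone stereocentre (the later C3) lies next to an enolisable ketone in base. Ring C must be closed at a benzylic carbon through a cation or by activating one of two secondary alcohols. The final acid treatment meets two ortho-prenylphenols. The diprenylated ring B aldehyde must itself be made, so the regiochemical problem is moved, not removed, though it is easier to solve on a simple arene.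
- Comparison: Alternative 1 is the stronger on independence from natural supply and on the timing of the prenylation. The chosen route offers a handful of steps against well over a dozen, and it builds no stereocentre.

**Alternative 2:** The cut is the C2–C3 bond.
- Key step: the precursor A4 is a mixed O-aryl O-methyl acetal of the ring B aldehyde. Its aryl oxygen is O1 of a ring A that bears, ortho to it, the Z-bis(silyloxy) enol ether of the C4–C3 unit. A confined chiral silylium imidodiphosphorimidate catalyst would remove methoxide, and C3 of the enol silane would attack the oxocarbenium ion spanning O1 and C2 in a six-membered closure. The product would be the pentasilyl ether A3, with both stereocentres set under the influence of the chiral counter-anion; fluoride would then free the target.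
- For it: one catalytic step makes ring C and both stereocentres. Either enantiomer and many analogues become accessible. The union of the ring A and ring B fragments is convergent. All five protecting groups leave under fluoride, which suits the prenyl groups better than acid.
- Against it: the cation is stabilised by the 2,4-dioxygenated aryl ring, so it is long-lived, loosely ion-paired and liable to close without control by the anion. The strongly acidic catalyst meets two trisubstituted alkenes next to aryl oxygens, the classical setting for chroman formation. Five bulky silyl ethers must fit into a confined anion. A4, an acetal of a hindered phenol beside a tetrasubstituted enol ether, is hard to make and to keep. A closure of this kind on a flavanone skeleton would first have to be developed, and the diprenylated ring B aldehyde is needed here as well.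
- Comparison: Alternative 2 is stronger on generality and on control of absolute configuration by a catalyst. The chosen route needs no such control at all, because 1 supplies C2 and C3, and it confines its risk to one thermal step.

**Alternative 3:** The cuts are the O1–C2 and C3–C4 bonds.
- Key step: a chiral phosphoric acid would ionise the salicylaldehyde dimethyl acetal A6 to a 4-methoxy ortho-quinone methide, which would add across the E-styrylsilane A7 in a hetero-[4+2] cycloaddition. The product would be the 2,3-trans 3-silyl-4-methoxyflavan A5. Oxidation of the C–Si bond with retention would give the 3-hydroxyl, C4 would be raised to the ketone, and four methoxymethyl ethers removed.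
- For it: the step is convergent and forms two bonds. The E geometry of A7 maps directly onto the 2,3-trans relationship. The regiochemistry is backed both by the benzylic position and by the β-effect of silicon.
- Against it: a vinylsilane is a weak partner for a stabilised quinone methide, and a stepwise pathway can end in loss of silicon instead of ring closure. After the cycloaddition the C3–Si bond must be oxidised and C4 brought from the ether to the ketone level in the right order, since a silyl group next to a ketone would be lost and not oxidised. That is done next to two prenyl groups and electron-rich rings. The closing acid treatment again endangers the ortho-prenylphenols. The sequence after the key step alone is longer than the whole chosen route.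
- Comparison: Alternative 3 is stronger on convergence and on freedom to vary ring A and ring B. The chosen route is much shorter, needs one protecting group and requires no adjustment of oxidation level.

Key step: step 4

Assumption: (2R,3R)-dihydromorin 1 is bought as the enantiopure natural product; the carbonate 7 is made in one step in case it is not stocked.

## Route

**Step 1**
Reactants: 1 (2R,3R)-dihydromorin; 2 chlorotriisopropylsilane
Product: 3 (2R,3R)-7-O-(triisopropylsilyl)dihydromorin
Conditions: TIPSCl (1.05 equiv), i-Pr2NEt (1.2 equiv), DMF, −20 to 0 °C
Reagents that add atoms: chlorotriisopropylsilane (2), CC(C)[Si](Cl)(C(C)C)C(C)C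
Why: Silylation under acidity control: the 7-OH, para to the C4 carbonyl, is clearly the most acidic hydroxyl and is the one ionised by the amine, while the bulky silyl chloride is slow at the flanked 2'-OH and at the hydrogen-bonded 5-OH, so one equivalent at low temperature should cap O7 only. Triisopropylsilyl is chosen because an aryl silyl ether of this size should withstand the transient alkoxide of step 3 and the hot amine of step 4, yet the electron-poor O7–Si bond leaves readily with fluoride.

**Step 2**
Reactants: 4 2-methylbut-3-en-2-ol; 5 di-tert-butyl dicarbonate
Product: 7 tert-butyl 2-methylbut-3-en-2-yl carbonate, via lithium 2-methylbut-3-en-2-olate 6 (not isolated)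
Conditions: n-BuLi (1.0 equiv), THF, −78 to 0 °C; then Boc2O, 0 °C to rt; H2O
Reagents that add atoms: di-tert-butyl dicarbonate (5), CC(C)(C)OC(=O)OC(=O)OC(C)(C)C
Why: O-Acylation of the lithium alkoxide 6 with the dicarbonate is the usual way to the mixed tert-butyl carbonate of a tertiary allylic alcohol; prior deprotonation is used because the hindered alcohol acylates too slowly under amine catalysis.

**Step 3**
Reactants: 3 (2R,3R)-7-O-(triisopropylsilyl)dihydromorin; 7 tert-butyl 2-methylbut-3-en-2-yl carbonate (2.6 equiv)
Product: 9 (2R,3R)-2',4'-bis-O-(2-methylbut-3-en-2-yl)-7-O-(triisopropylsilyl)dihydromorin, via 4'-mono-ether 8 (not isolated)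
Conditions: Pd(PPh3)4 (5 mol %), THF (degassed), 0–4 °C, dark
Reagents that add atoms: tert-butyl 2-methylbut-3-en-2-yl carbonate (7), C=CC(C)(C)OC(=O)OC(C)(C)C
Why: Decarboxylative Tsuji–Trost O-allylation: zerovalent palladium ionises 7 to a 1,1-dimethyl-π-allyl complex, CO2 and tert-butoxide, which deprotonates a phenol, and the phenoxide attacks the more substituted allyl terminus under kinetic control at low temperature, first at the open 4'-OH (8) and then at the 2'-OH. The chelated 5-OH and the aliphatic 3-OH are far poorer nucleophiles, and because no free base is present the α-ketol and C2 are not exposed to epimerising conditions.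

**Step 4**
Reactants: 9 (2R,3R)-2',4'-bis-O-(2-methylbut-3-en-2-yl)-7-O-(triisopropylsilyl)dihydromorin
Product: 13 7-O-(triisopropylsilyl) Cathayanon I, via 5'-prenyl dienone 10 (not isolated), via 5'-prenyl 4'-phenol 11 (not isolated), via 3',5'-diprenyl dienone 12 (not isolated)
Conditions: PhNEt2 (degassed, 0.05 M), 130 °C, Ar, dark
Reagents that add atoms: none
Why: Two thermal aromatic Claisen rearrangements of aryl 1,1-dimethylallyl ethers, the standard route to ortho-prenylphenols, run in one flask; each is a concerted suprafacial [3,3] shift through a chair-like transition state that joins the unsubstituted CH2 terminus to an ortho ring carbon with allylic inversion, so that the tertiary ether becomes a 3-methylbut-2-enyl group and the cyclohexadienone formed (10, later 12) enolises to the phenol (11, then 13). No ring is closed and no stereocentre is created; C2 and C3 are spectators, and because both ring B oxygens are alkylated at the start the quinone methide route to C2 epimerisation stays shut until the phenols appear. The selectivity needed is positional: the 2'-ether can give a prenyl group only at C3' (its other ortho carbon C1' is quaternary, and a dienone formed there returns to the ether), so the 4'-ether has to take C5' and not C3'. Three features of 9 favour this: the alkoxy group at C2', meta to O4', directs ortho migration to the carbon para to itself (C5'), as meta donors generally do in aryl allyl ethers; C3' is the more crowded site, lying between two tertiary alkoxy groups; and once either group has reached its proper carbon the other has only one open ortho position left. A relay through the para position cannot be relied on, because a second [3,3] shift inverts the allyl unit again and would put a 1,1-dimethylallyl group on C5'; what can rescue material that goes from O4' to C3' first is the 3',3'-diprenyl dienone formed from the remaining 2'-ether, which can hand one prenyl group back to O4' by a retro-Claisen shift and so reach C5' by a third shift. The moderate temperature that tertiary allyl ethers allow and the amine solvent are meant to hold back acid-catalysed chroman formation, loss of the allyl unit by elimination and opening of ring C; the chelated 5-OH, the 3-OH and the 7-O-silyl ether take no part.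

**Step 5**
Reactants: 13 7-O-(triisopropylsilyl) Cathayanon I
Product: 14 Cathayanon I
Conditions: Bu4NF (1.1 equiv), AcOH (1.5 equiv), THF, 0 °C
Reagents that add atoms: none
Why: Fluoride-mediated cleavage of an aryl silyl ether; the 7-phenoxide is a very good leaving group on silicon, so the reaction should be fast at 0 °C, and acetic acid keeps the medium from turning basic, which protects C2, the α-ketol and the air-sensitive polyphenol. The prenyl groups are inert to fluoride.

## Compound list

1 | (2R,3R)-dihydromorin, (2R,3R)-2-(2,4-dihydroxyphenyl)-3,5,7-trihydroxy-2,3-dihydro-4H-chromen-4-one | Oc1ccc([C@H]2Oc3cc(O)cc(O)c3C(=O)[C@@H]2O)c(O)c1 | starting material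
2 | chlorotriisopropylsilane | CC(C)[Si](Cl)(C(C)C)C(C)C | starting material
3 | (2R,3R)-7-O-(triisopropylsilyl)dihydromorin | Oc1ccc([C@H]2Oc3cc(O[Si](C(C)C)(C(C)C)C(C)C)cc(O)c3C(=O)[C@@H]2O)c(O)c1 | intermediate
4 | 2-methylbut-3-en-2-ol | C=CC(C)(C)O | starting material
5 | di-tert-butyl dicarbonate | CC(C)(C)OC(=O)OC(=O)OC(C)(C)C | starting material
6 | lithium 2-methylbut-3-en-2-olate | [Li+].[O-]C(C)(C)C=C | intermediate
7 | tert-butyl 2-methylbut-3-en-2-yl carbonate | C=CC(C)(C)OC(=O)OC(C)(C)C | intermediate
8 | (2R,3R)-4'-O-(2-methylbut-3-en-2-yl)-7-O-(triisopropylsilyl)dihydromorin | C=CC(C)(C)Oc1ccc([C@H]2Oc3cc(O[Si](C(C)C)(C(C)C)C(C)C)cc(O)c3C(=O)[C@@H]2O)c(O)c1 | intermediate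
9 | (2R,3R)-2',4'-bis-O-(2-methylbut-3-en-2-yl)-7-O-(triisopropylsilyl)dihydromorin | C=CC(C)(C)Oc1ccc([C@H]2Oc3cc(O[Si](C(C)C)(C(C)C)C(C)C)cc(O)c3C(=O)[C@@H]2O)c(OC(C)(C)C=C)c1 | intermediate
10 | cyclohexa-2,4-dienone from the first shift: ring B with C4'=O and sp3 C5' (H and prenyl, configuration at C5' not defined), 2'-ether intact, (2R,3R) | CC(C)=CCC1C=C([C@H]2Oc3cc(O[Si](C(C)C)(C(C)C)C(C)C)cc(O)c3C(=O)[C@@H]2O)C(OC(C)(C)C=C)=CC1=O | intermediate
11 | (2R,3R)-5'-prenyl-2'-O-(2-methylbut-3-en-2-yl)-7-O-(triisopropylsilyl)dihydromorin (4'-OH free) | CC(C)=CCc1cc([C@H]2Oc3cc(O[Si](C(C)C)(C(C)C)C(C)C)cc(O)c3C(=O)[C@@H]2O)c(OC(C)(C)C=C)cc1O | intermediate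
12 | cyclohexa-2,4-dienone from the second shift: ring B with C2'=O and sp3 C3' (H and prenyl, configuration at C3' not defined), 4'-OH, 5'-prenyl, (2R,3R) | CC(C)=CCC1=C(O)C(CC=C(C)C)C(=O)C([C@H]2Oc3cc(O[Si](C(C)C)(C(C)C)C(C)C)cc(O)c3C(=O)[C@@H]2O)=C1 | intermediate
13 | 7-O-(triisopropylsilyl) Cathayanon I, (2R,3R) | CC(C)=CCc1cc([C@H]2Oc3cc(O[Si](C(C)C)(C(C)C)C(C)C)cc(O)c3C(=O)[C@@H]2O)c(O)c(CC=C(C)C)c1O | intermediate
14 | Cathayanon I, (2R,3R)-2-[2,4-dihydroxy-3,5-bis(3-methylbut-2-enyl)phenyl]-3,5,7-trihydroxy-2,3-dihydro-4H-chromen-4-one | CC(C)=CCc1cc([C@H]2Oc3cc(O)cc(O)c3C(=O)[C@@H]2O)c(O)c(CC=C(C)C)c1O | target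

## Step count and least certain steps

Total step count: 5. Longest linear sequence: 4 steps (1 to 3 to 9 to 13 to 14); step 2 is a one-step side branch.

**Step 4 (key step).** The main danger is misdirection of the first migration. If the 4'-allyl unit goes to C3' before the 2'-ether has reacted, the 2'-ether has no free ortho carbon left. It can then only pass through a crowded 3',3'-disubstituted dienone, from which transfer to C5' with double inversion leaves a 1,1-dimethylallyl group there. The same outcome follows if the 2'-ether attacks C1' and the group travels on to the para position. Other possible losses: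
- elimination of the tertiary allyl unit as a diene at the reaction temperature;
- opening of ring C through a quinone methide once the ring B phenols are free, with partial epimerisation at C2 or isomerisation of the ketol;
- silyl transfer from O7 to a new phenol.

Fallback: it sets out from 3 and comes back at 13, and it replaces the one-flask double shift by two single shifts whose direction is forced.
- A second silylation of 3 (TIPSCl, imidazole, DMF) should go to the unhindered 4'-OH and give (2R,3R)-7,4'-bis-O-(triisopropylsilyl)dihydromorin F1.
- The remaining 2'-OH is alkylated with 7 under Pd(PPh3)4 to the 2'-O-(2-methylbut-3-en-2-yl) ether F2. Its only open ortho carbon is C3', so heating in PhNEt2 should give (2R,3R)-3'-prenyl-7,4'-bis-O-(triisopropylsilyl)dihydromorin F3.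
- Bu4NF/AcOH removes both silyl groups to give (2R,3R)-3'-prenyldihydromorin F4, and the 7-OH is silylated again as in step 1 to (2R,3R)-3'-prenyl-7-O-(triisopropylsilyl)dihydromorin F5.
- The 4'-OH is more accessible than the 2'-OH, which now lies between the prenyl group and C1'. It is alkylated with one equivalent of 7 to the 4'-O-(2-methylbut-3-en-2-yl) ether F6.
- In F6 the ether oxygen finds C3' and the para carbon C1' occupied and only C5' open, so the second rearrangement should lead to 13.

The price is five additional steps.

**Step 3.** The zerovalent palladium catalyst can re-ionise the tertiary aryl ethers once formed and let them collapse to the linear prenyl ethers, which would later deliver the allyl unit the wrong way round. Alkylation may also stop at the mono-ether stage because the 2'-OH is hindered, or spread to the 5-OH if the excess of 7 is too large.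

Fallback: it sets out from 3 and returns at 9, and it makes the O–C(CH3)2 bond by a reaction that cannot give the linear isomer. Copper-catalysed propargylation of 3 with 3-chloro-3-methylbut-1-yne (CuCl2, DBU, MeCN, 0 °C) should give (2R,3R)-2',4'-bis-O-(2-methylbut-3-yn-2-yl)-7-O-(triisopropylsilyl)dihydromorin F7. Semihydrogenation of F7 (H2, Pd/CaCO3 poisoned with Pb(OAc)2, quinoline, EtOAc) gives 9. The price is one more step and a short exposure of the free ring B phenols to an amidine base, which is why this is not the first choice.

**Step 1.** Silylation may not stay at O7: a second silyl group can enter at the 4'-OH, or the silyl group can move from the good leaving group O7 to a ring B phenoxide during this step or step 3.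

Fallback: it sets out from 1 and returns at 14, and it replaces the silyl ether by an acetal introduced by alkylation of the most acidic phenoxide. With MOMCl (1.05 equiv) and i-Pr2NEt in CH2Cl2/DMF at 0 °C, 1 should give (2R,3R)-7-O-(methoxymethyl)dihydromorin F8. F8 is taken through the chemistry of steps 3 and 4 to the bis-ether (2R,3R)-2',4'-bis-O-(2-methylbut-3-en-2-yl)-7-O-(methoxymethyl)dihydromorin F9 and then to 7-O-(methoxymethyl) Cathayanon I F10. Mild acid (HCl in MeOH, rt) removes the acetal from F10 to give 14. The drawback is the acidic last step next to two ortho-prenylphenols, which has to be kept short and cold.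

## Further compounds

F1 | step 4 | (2R,3R)-7,4'-bis-O-(triisopropylsilyl)dihydromorin | CC(C)[Si](Oc1ccc([C@H]2Oc3cc(O[Si](C(C)C)(C(C)C)C(C)C)cc(O)c3C(=O)[C@@H]2O)c(O)c1)(C(C)C)C(C)C
F2 | step 4 | (2R,3R)-2'-O-(2-methylbut-3-en-2-yl)-7,4'-bis-O-(triisopropylsilyl)dihydromorin | CC(C)[Si](Oc1ccc([C@H]2Oc3cc(O[Si](C(C)C)(C(C)C)C(C)C)cc(O)c3C(=O)[C@@H]2O)c(OC(C)(C)C=C)c1)(C(C)C)C(C)C
F3 | step 4 | (2R,3R)-3'-prenyl-7,4'-bis-O-(triisopropylsilyl)dihydromorin | CC(C)=CCc1c(O)c([C@H]2Oc3cc(O[Si](C(C)C)(C(C)C)C(C)C)cc(O)c3C(=O)[C@@H]2O)ccc1O[Si](C(C)C)(C(C)C)C(C)C
F4 | step 4 | (2R,3R)-3'-prenyldihydromorin | CC(C)=CCc1c(O)c([C@H]2Oc3cc(O)cc(O)c3C(=O)[C@@H]2O)ccc1O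
F5 | step 4 | (2R,3R)-3'-prenyl-7-O-(triisopropylsilyl)dihydromorin | CC(C)=CCc1c(O)c([C@H]2Oc3cc(O[Si](C(C)C)(C(C)C)C(C)C)cc(O)c3C(=O)[C@@H]2O)ccc1O
F6 | step 4 | (2R,3R)-3'-prenyl-4'-O-(2-methylbut-3-en-2-yl)-7-O-(triisopropylsilyl)dihydromorin | CC(C)=CCc1c(O)c([C@H]2Oc3cc(O[Si](C(C)C)(C(C)C)C(C)C)cc(O)c3C(=O)[C@@H]2O)ccc1OC(C)(C)C=C
F7 | step 3 | (2R,3R)-2',4'-bis-O-(2-methylbut-3-yn-2-yl)-7-O-(triisopropylsilyl)dihydromorin | C#CC(C)(C)Oc1ccc([C@H]2Oc3cc(O[Si](C(C)C)(C(C)C)C(C)C)cc(O)c3C(=O)[C@@H]2O)c(OC(C)(C)C#C)c1
F8 | step 1 | (2R,3R)-7-O-(methoxymethyl)dihydromorin | Oc1ccc([C@H]2Oc3cc(OCOC)cc(O)c3C(=O)[C@@H]2O)c(O)c1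
F9 | step 1 | (2R,3R)-2',4'-bis-O-(2-methylbut-3-en-2-yl)-7-O-(methoxymethyl)dihydromorin | C=CC(C)(C)Oc1ccc([C@H]2Oc3cc(OCOC)cc(O)c3C(=O)[C@@H]2O)c(OC(C)(C)C=C)c1
F10 | step 1 | 7-O-(methoxymethyl) Cathayanon I, (2R,3R) | CC(C)=CCc1cc([C@H]2Oc3cc(OCOC)cc(O)c3C(=O)[C@@H]2O)c(O)c(CC=C(C)C)c1O
A1 | alternative 1 | 2,4,6-trihydroxyphenyl ketone carrying the trans-acetonide of the C2/C3 diol and ring B as bis(methoxymethyl) ether, configuration as in the SMILES | CC(C)=CCc1cc([C@@H]2OC(C)(C)O[C@H]2C(=O)c3c(O)cc(O)cc3O)c(OCOC)c(CC=C(C)C)c1OCOC
A2 | alternative 1 | methyl 3,5,7-trioxo-7-(dioxolanyl)heptanoate, open-chain precursor of A1, configuration as in the SMILES | CC(C)=CCc1cc([C@@H]2OC(C)(C)O[C@H]2C(=O)CC(=O)CC(=O)CC(=O)OC)c(OCOC)c(CC=C(C)C)c1OCOC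
A3 | alternative 2 | (2R,3R)-penta-O-(tert-butyldimethylsilyl) Cathayanon I | CC(C)=CCc1cc([C@H]2Oc3cc(O[Si](C)(C)C(C)(C)C)cc(O[Si](C)(C)C(C)(C)C)c3C(=O)[C@@H]2O[Si](C)(C)C(C)(C)C)c(O[Si](C)(C)C(C)(C)C)c(CC=C(C)C)c1O[Si](C)(C)C(C)(C)C
A4 | alternative 2 | O-aryl O-methyl acetal of the ring B aldehyde with the Z-bis(silyloxy) enol ether on ring A, acetal carbon racemic | CC(C)=CCc1cc(C(OC)Oc2cc(O[Si](C)(C)C(C)(C)C)cc(O[Si](C)(C)C(C)(C)C)c2/C(O[Si](C)(C)C(C)(C)C)=C/O[Si](C)(C)C(C)(C)C)c(O[Si](C)(C)C(C)(C)C)c(CC=C(C)C)c1O[Si](C)(C)C(C)(C)C
A5 | alternative 3 | 2,3-trans-2,4-cis 3-(benzyldimethylsilyl)-4-methoxyflavan, tetrakis(methoxymethyl) ether | CC(C)=CCc1cc([C@H]2Oc3cc(OCOC)cc(OCOC)c3[C@@H](OC)[C@@H]2[Si](C)(C)Cc4ccccc4)c(OCOC)c(CC=C(C)C)c1OCOC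
A6 | alternative 3 | 2-(dimethoxymethyl)-3,5-bis(methoxymethoxy)phenol | COCOc1cc(O)c(C(OC)OC)c(OCOC)c1
A7 | alternative 3 | benzyl(dimethyl)[(E)-2-[2,4-bis(methoxymethoxy)-3,5-bis(3-methylbut-2-enyl)phenyl]ethenyl]silane | CC(C)=CCc1cc(/C=C/[Si](C)(C)Cc2ccccc2)c(OCOC)c(CC=C(C)C)c1OCOC
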